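Whether to feed Z slowly or charge it at once is the choice here, and two chemists differ on it.

| flask | Q | G | Z | temperature | remark | time |
|---|---|---|---|---|---|---|
| Wednesday's | 0.010 M | 0.010 M | 2.2 equiv (fed, over 30 min) | 75 °C | run made earlier |  |
| Sunday's | 0.040 M | 0.040 M | 2.2 equiv (fed, over 30 min) | 86 °C | run made earlier |  |
| south | 0.020 M | 0.020 M | 2.20 equiv (fed, over 30 min) | 80 °C |  | 30 min |
| west | 0.020 M | 0.020 M | 2.20 equiv | 80 °C | everything together at the start | 15 min |

| run | time / min | E / % | J / % |
|---|---|---|---|
| Wednesday's | 3.00 | 1.2 | 0.5 |
| Wednesday's | 10.0 | 2.1 | 2.0 |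
| Wednesday's | 15.0 | 7.3 | 2.5 |
| Wednesday's | 25.0 | 12.7 | 5.1 |
| Wednesday's | 40.0 | 22.5 | 8.8 |
| Sunday's | 3.00 | 1.1 | 0.2 |
| Sunday's | 10.0 | 11.9 | 4.3 |
| Sunday's | 15.0 | 17.5 | 8.8 |
| Sunday's | 25.0 | 32.8 | 14.8 |
| Sunday's | 40.0 | 42.0 | 23.1 |

(each reading ± 1 percentage point)

- Z is single-handed; Q and G are mirror images of each other, charged as a racemate, each of them at the stated concentration
- what may be going on: Z + Q -> E; Z + G -> J; Q <-> G; 2 Z -> X; Z -> D
- the handed part of Z does not stay in what it makes, so the products of the two hands are mirror images too

1. the flask that ends with the higher share of E in all that became E or J, or "neither" when 2 percentage points or less lies between them (south / west / neither)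
2. share of E in all that became E or J, south
3. share of E in all that became E or J, west

Let q = 1 − 2E and g = 1 − 2J, with E and J as fractions of Q and G together. These are the parts of each hand that have not become product.

The first chemist, who made the forecast, takes Q and G as separately consumed. On my own reckoning of that view, Z enters Z + Q -> E and Z + G -> J to the same power. It therefore cancels from the ratio of the two rates, and a feed schedule drops out if Q and G do not interconvert. What remains is the selectivity factor of a kinetic resolution, s = ln q / ln g. I read it from the last readings: 3.09 on Wednesday's run and 2.96 on Sunday's, so I carry their mean, 3.02. With s held, the share of E follows from q; as read, it is 71.9% in Wednesday's last reading and 64.5% in Sunday's.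

The second chemist points to Q <-> G. South runs twice as long as west, which gives inversion more time to refill Q, so he expects south to end above west by more than 2 percentage points.

The forecast is neither, with south at 71% and west at 70%. Its ground: “The share of E depends almost entirely on how far the reaction has gone”.

The simulation gives neither, with south at 69.9% and west at 69.9%. At the asked time Q <-> G makes no difference to south's share.

    Z + Q → E (k = 2.10 /M/min, Ea = 50.0 kJ/mol)
    Z + G → J (k = 0.720 /M/min, Ea = 58.0 kJ/mol)
    Q ⇌ G (k = 0.00420 /min, Ea = 111 kJ/mol)
    2 Z → X (k = 0.660 /M/min, Ea = 73.0 kJ/mol)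
    Z → D (k = 4.00 × 10⁻⁵ /min, Ea = 127 kJ/mol)
    (constants at 80 °C)

South's E and J at 30.0 min give ln q / ln g = 2.98, beside the carried 3.02. The second chemist's step has its region at long times: Q <-> G has a relaxation half-life of 82.5 min in west, and south at 300 min, ten times its asked time, holds a share of 65.6%, above the 59.7% that s gives from south's E. West read at 40 min holds E at 36.6%, from which s gives J at 17.6% and a share of 67.5%. That flask holds J at 17.4% and a share of 67.7%.

(Readings and results were computed on assumed constants.)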